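## Retrosynthetic overview
1. All atoms come from dihydrocaffeic acid 1 (activated as its succinimidyl ester 2) and spermine 3. No C–C bond and no ring is made, since both arenes are bought with 1. Every strategic bond is an amide C–N bond.
2. Disconnection a: the two secondary-amide C–N bonds at the primary nitrogens N1 and N14 lead back to symmetric kukoamine A 4 (two parts 2 plus 3), so no desymmetrisation is needed at that stage.
3. Disconnection b (key): the tertiary-amide C–N bond at N10 leads back to 4 by moving one acyl group from N14 to N10, a 1,5 N→N shift through a six-membered adduct. Salicylaldehyde 5 pulls the shift uphill as imine 6. One proton per molecule stops it after one end. Hydrolysis of 6 gives kukoamine B 7.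

Assumption: the target has no stereocentre and no stereogenic C=C bond, so it is achiral and needs no enantiocontrol. Only the transient imine 6 has a geometry (E).
Numbering: the spermine nitrogens are called N1, N5, N10 and N14 along the chain. In 7, N1 is a secondary amide, N5 a free secondary amine, N10 a tertiary amide and N14 a free primary amine.

## Route

Step 1
Reactants: 1 dihydrocaffeic acid
Product: 2 succinimidyl dihydrocaffeate
Conditions: HOSu (1.05 equiv), DCC (1.05 equiv), THF, 0 °C to rt, Ar; filter, crystallise
Reagents that add atoms: N-hydroxysuccinimide, O=C1CCC(=O)N1O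
Why: In this carbodiimide active-ester formation the O-acylisourea is intercepted by the acidic, nucleophilic N–OH much faster than by the catechol OH groups when no acyl-transfer catalyst is present, which gives an isolable crystalline ester with no phenol protection.

Step 2
Reactants: 2 succinimidyl dihydrocaffeate (2.05 equiv); 3 spermine
Product: 4 kukoamine A
Conditions: degassed DMF, −20 °C to rt, Ar; C18 chromatography
Reagents that add atoms: none
Why: In this active-ester aminolysis (amide coupling) succinimidyl esters acylate the two unhindered primary amines of a polyamine far faster than the secondary amines at low temperature, phenols do not compete, and symmetry means only one diamide can form.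

Step 3
Reactants: 4 kukoamine A; 5 salicylaldehyde (2 equiv)
Product: 7 kukoamine B, via N14-salicylidene kukoamine B 6 (not isolated)
Conditions: MsOH (1.05 equiv), 2-pyridone (20 mol%), degassed n-BuOH (0.2 M), reflux (117 °C), Ar, 48 h; then 0.5 M aq MsOH, rt, 1 h, EtOAc wash; NaHCO3 to pH 9, 0 °C; C18 chromatography, lyophilise
Reagents that add atoms: none
Why: Proposed new method: a proton-gated, trap-driven, contra-thermodynamic 1,5 N→N acyl shift (intramolecular transamidation), in which the one free secondary amine of the mono-mesylate of 4 adds to the amide carbonyl three carbons away through a six-membered tetrahedral adduct (2-pyridone and the catechols shuttle protons) and expels the terminal nitrogen as a primary amine, this uphill isomer is drained by 5 as the hydrogen-bonded salicylimine 6 (a secondary amine cannot give an imine), the single proton then rests on N5 as the only basic nitrogen left so that the second end is switched off both kinetically and thermodynamically, and aqueous acid finally frees N14 as an ammonium that cannot shift back; the closest known reaction types are the Zip-type transamidation of N-(3-aminopropyl) amides, which runs only in the opposite, downhill direction, and the selective masking of primary amines of polyamines as salicylidene imines.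

## Compound list
1 | 3-(3,4-dihydroxyphenyl)propanoic acid (dihydrocaffeic acid) | OC(=O)CCc1ccc(O)c(O)c1 | starting material
2 | 2,5-dioxopyrrolidin-1-yl 3-(3,4-dihydroxyphenyl)propanoate (succinimidyl dihydrocaffeate) | O=C(CCc1ccc(O)c(O)c1)ON1C(=O)CCC1=O | intermediate
3 | spermine (N,N'-bis(3-aminopropyl)butane-1,4-diamine) | NCCCNCCCCNCCCN | starting material
4 | kukoamine A (N1,N14-bis(dihydrocaffeoyl)spermine) | O=C(CCc1ccc(O)c(O)c1)NCCCNCCCCNCCCNC(=O)CCc1ccc(O)c(O)c1 | intermediate
5 | salicylaldehyde (2-hydroxybenzaldehyde) | O=Cc1ccccc1O | starting material
6 | N14-salicylidene kukoamine B, (E)-imine, present in the flask as its N5 ammonium mesylate | Oc1ccccc1/C=N/CCCN(CCCCNCCCNC(=O)CCc1ccc(O)c(O)c1)C(=O)CCc1ccc(O)c(O)c1 | intermediate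
7 | kukoamine B (N1,N10-bis(dihydrocaffeoyl)spermine), achiral | NCCCN(CCCCNCCCNC(=O)CCc1ccc(O)c(O)c1)C(=O)CCc1ccc(O)c(O)c1 | target

## Step count and risks
Total step count: 3. Longest linear sequence: 3 (1 → 2 → 4 → 7).

**Most likely to fail: step 3 (the proposed new step).**
- The attack of a secondary amine on a secondary amide may be too slow at 117 °C.
- Compound 5 may hold the amine/amide pair of 4 as a cyclic N-acyl aminal. This is reversible and returns 4 on acid work-up.
- Iminium species may add to the catechol rings in a Mannich-type reaction.
- An error in the acid stoichiometry would let the second end shift.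
- Unreacted 4 is separated and recovered on C18.
- Compound 7 is best stored as its mesylate, because the free base can drift back to 4 on heating.

The fallback uses only known chemistry. It sets out from 3 (together with 2) and comes back at 7. Slow addition of 2 to a four-fold excess of 3 at −20 °C gives N1-(dihydrocaffeoyl)spermine F4. One equivalent of aqueous formaldehyde closes the remaining free 1,3-diamine end to N10,N14-methylene-N1-(dihydrocaffeoyl)spermine F5, a hexahydropyrimidine that hides N10 as a tertiary aminal nitrogen. Boc2O (2.1 equiv, MeOH, no base) caps the two remaining NH groups to give N5,N14-di-Boc-N10,N14-methylene-N1-(dihydrocaffeoyl)spermine F6. Malonic acid and pyridine in refluxing EtOH take out the methylene bridge (Knoevenagel-type scavenging) to give N5,N14-di-Boc-N1-(dihydrocaffeoyl)spermine F7, whose only free amine is N10. Acylation with 2, iPr2NEt and DMF at 40 °C gives N5,N14-di-Boc-kukoamine B F8. HCl in dioxane followed by neutralisation delivers 7.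

**Second: step 2.**
- Partial acylation of N5 or N10 may occur.
- Air oxidation of the catecholate–ammonium salt is possible.
- The very polar product may be hard to purify.

The fallback sets out from 3 and comes back at 4. Aqueous formaldehyde (2 equiv) converts 3 quantitatively into 1,4-bis(hexahydropyrimidin-1-yl)butane F2, in which N5 and N10 are tertiary and cannot be acylated. Treatment with 2 (2.2 equiv, iPr2NEt, DMF) gives 1,4-bis[3-(dihydrocaffeoyl)hexahydropyrimidin-1-yl]butane F3, which can be purified on silica. Malonic acid and pyridine in refluxing EtOH remove both methylene bridges to give 4.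

**Third: step 1.**
- The unprotected catechol may self-acylate to oligomeric esters.
- Removal of the urea may be incomplete.

The fallback sets out from 1 and comes back at 4 without any coupling reagent. Fischer esterification (MeOH, cat. H2SO4, reflux) gives methyl 3-(3,4-dihydroxyphenyl)propanoate F1. Heating F1 with 3 (0.5 equiv) in degassed MeOH at 65 °C under Ar gives 4 directly by thermal ester aminolysis, which is selective for primary amines.

## Further compounds
F1 | step 1 | methyl 3-(3,4-dihydroxyphenyl)propanoate | COC(=O)CCc1ccc(O)c(O)c1
F2 | step 2 | 1,4-bis(hexahydropyrimidin-1-yl)butane | C1CNCN(C1)CCCCN1CCCNC1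
F3 | step 2 | 1,4-bis[3-(dihydrocaffeoyl)hexahydropyrimidin-1-yl]butane | O=C(CCc1ccc(O)c(O)c1)N1CCCN(C1)CCCCN1CCCN(C1)C(=O)CCc1ccc(O)c(O)c1
F4 | step 3 | N1-(dihydrocaffeoyl)spermine | NCCCNCCCCNCCCNC(=O)CCc1ccc(O)c(O)c1
F5 | step 3 | N10,N14-methylene-N1-(dihydrocaffeoyl)spermine | C1CNCN(C1)CCCCNCCCNC(=O)CCc1ccc(O)c(O)c1
F6 | step 3 | N5,N14-di-Boc-N10,N14-methylene-N1-(dihydrocaffeoyl)spermine | CC(C)(C)OC(=O)N1CCCN(C1)CCCCN(CCCNC(=O)CCc1ccc(O)c(O)c1)C(=O)OC(C)(C)C
F7 | step 3 | N5,N14-di-Boc-N1-(dihydrocaffeoyl)spermine | CC(C)(C)OC(=O)NCCCNCCCCN(CCCNC(=O)CCc1ccc(O)c(O)c1)C(=O)OC(C)(C)C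
F8 | step 3 | N5,N14-di-Boc-kukoamine B | CC(C)(C)OC(=O)NCCCN(CCCCN(CCCNC(=O)CCc1ccc(O)c(O)c1)C(=O)OC(C)(C)C)C(=O)CCc1ccc(O)c(O)c1
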